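A single first-order constant cannot describe the south-east run: read from substrate, it slides from 0.0261 h⁻¹ at 4.00 h to 0.0181 h⁻¹ at 50.0 h. This run is the flask asked about, followed so far.

- south-east: substrate 0.31 M; coupling partner 1.1 equiv; scavenger 1.2 equiv; the very flask that is asked about, followed so far
- flask: substrate 0.31 M; coupling partner 1.10 equiv; scavenger 1.20 equiv; time 5.0 d

south-east run (percent of the substrate charged)

| time / h | substrate / % | product / % |
|---|---|---|
| 4.00 | 90.1 | 10.3 |
| 6.00 | 85.7 | 14.0 |
| 10.0 | 78.0 | 22.1 |
| 20.0 | 63.8 | 36.1 |
| 30.0 | 53.8 | 45.8 |
| 50.0 | 40.4 | 59.4 |

(standard deviation of a reading: 0.3 percentage points)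

- part of the substrate that has reacted at 5.0 d
- share of the unused coupling partner that is free and not bound as idle adduct, at 5.0 d

- the earlier runs do not show how much of coupling partner is bound; that part of a forecast is a guess

The drift points to c(coupling partner), taken to fall one for one with c(substrate) and to stay 0.100 above it. With the rate proportional to c(substrate)·c(coupling partner), the integrated law turns the last reading into κ, the second-order constant times the substrate charge: 0.0252 h⁻¹. The reading at 20.0 h gives 0.0251 h⁻¹.

Two extremes bracket the part reacted at 5.0 d. With c(coupling partner) held at its charge, the pseudo-first-order case, the reckoning gives 96.4 %; with no excess, plain second order, it gives 75.1 %. My reckoning for the flask falls between, at 79.5 %, nearer the second-order end, because by then the excess is about half of the substrate left. The readings show nothing of c(idle adduct), so the free share stays a guess.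

The forecast says 79.5 % of the substrate reacted and 80 % of the unused coupling partner free: “So most partner is probably free, but this is a guess”. The flask gives 79.5 % reacted and 99.8 % free.

    scavenger + released group → scavenged by-product (k = 10.0 L mol⁻¹ h⁻¹)
    substrate + coupling partner ⇌ product + released group (K = 1.40, k = 0.0820 L mol⁻¹ h⁻¹)
    coupling partner + released group ⇌ idle adduct, settled at all times (K = 6.30 L mol⁻¹)

The neighbour flask, with 0.440 equiv of coupling partner and the other charges unchanged, makes coupling partner the limiting reagent. The same law with the same κ, the excess now substrate's by 0.560, gives 39.1 % at 5.0 d. That flask gives 39.1 %, with 11.1 % of its coupling partner remaining.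

The numbers in the tables stem from a simulated flask with made-up constants, and the scatter is random.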